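Labdane numbering is used throughout (ring A: C1–C5, C10; ring B: C5–C10; side chain C11–C16; C17 is the methyl on C8).

Retrosynthesis: after the C15 silyl ether and the two acetates, ring B is cut at C6–C7 and at C9–C10; this leaves ring A carrying C5, C6 and C10 (a cyclogeranyl C10 unit) and an open chain C7–C9/C11–C17 with the finished (13Z) side chain.
Enabling feature: in ring B, C9 is both the alkene carbon bonded to the quaternary C10 and the β-carbon of an oxygenated C7 (C7–C8=C9), and C6–C7 is a vicinal dioxygenated bond; a tertiary C10 radical can therefore add to C9 of an allenic C7 aldehyde, and the C7 ketyl of the enal so formed can close onto a C6 nitrile.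
Forward order: ring A from geranic acid (cyclisation, resolution, nitrile, tertiary oxalate); chain from nerol (oxidative cleavage, ketene Wittig, allenal); union of the two and closure of ring B in one flask; then C6 reduction, acetylation, desilylation.
Helpers and their removal: nitrile nitrogen (latent C6 ketone, lost as ammonia), oxalate (lost as CO2), allene (absorbed into the C8=C9 alkene), TBDPS ether (fluoride, last step).
Stereochemistry: C5 from resolution of α-cyclogeranic acid; C10 by radical addition trans to C5; C7 in the ketyl ring closure; C6 by hydride delivery to the α face; 13Z from nerol.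
Key step: step 14

In step 2 the 1-phenylethylamine enantiomer is chosen so that the salt of the (S)-acid is the less soluble diastereomer.

Step 1
Reactants: 1 geranic acid
Product: 2 rac-α-cyclogeranic acid
Conditions: H3PO4 (85 %), toluene, 90 °C
Reagents that add atoms: none
Why: Acid-promoted cation–olefin cyclisation, in which the tertiary cation from the 6,7-alkene is captured by the 2,3-alkene and loss of a ring proton should give mainly the β,γ-unsaturated α-isomer as the racemate (the new stereocentre is not controlled here).

Step 2
Reactants: 2 rac-α-cyclogeranic acid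
Product: 3 1-phenylethylammonium (S)-α-cyclogeranate
Conditions: 1-phenylethylamine (1.0 equiv; the enantiomer that crystallises with the (S)-acid), acetone, reflux to 0 °C, two recrystallisations
Reagents that add atoms: 1-phenylethylamine, CC(N)c1ccccc1
Why: Classical resolution through diastereomeric ammonium salts, which fixes the C5 configuration that later directs every other ring stereocentre.

Step 3
Reactants: 3 1-phenylethylammonium (S)-α-cyclogeranate
Product: 4 (S)-α-cyclogeranic acid
Conditions: 1 M HCl, Et2O, 0 °C
Reagents that add atoms: none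
Why: Acid–base liberation of the free acid from its ammonium salt, which does not touch the stereocentre.

Step 4
Reactants: 4 (S)-α-cyclogeranic acid
Product: 6 (S)-α-cyclogeranamide, via isobutyl mixed anhydride 5 (not isolated)
Conditions: i-BuOCOCl, N-methylmorpholine, THF, −15 °C; then NH3 (aq.), −15 to 0 °C
Reagents that add atoms: ammonia, N
Why: Mixed-anhydride amidation at low temperature with a weak base, chosen so that the α-stereocentre of the β,γ-unsaturated acid is not epimerised through a ketene or dienolate.

Step 5
Reactants: 6 (S)-α-cyclogeranamide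
Product: 7 (S)-α-cyclogeranonitrile
Conditions: (CF3CO)2O, pyridine, CH2Cl2, 0 °C
Reagents that add atoms: none
Why: Dehydration of a primary amide with trifluoroacetic anhydride/pyridine, mild enough to leave the allylic stereocentre untouched; the nitrile is the latent C6 ketone and makes C5 configurationally robust.

Step 6
Reactants: 7 (S)-α-cyclogeranonitrile
Product: 8 tertiary alcohol (2-hydroxy-2,6,6-trimethylcyclohexane-1-carbonitrile, C1 as in 7, both C2 epimers)
Conditions: Co(acac)2 (20 mol %), PhSiH3, O2 (1 atm), THF, rt
Reagents that add atoms: dioxygen, O=O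
Why: Mukaiyama hydration (metal-hydride hydrogen-atom transfer, then O2 capture) should give the Markovnikov tertiary alcohol at C10 without a cation that could move the alkene into conjugation with the nitrile; the C10 epimer mixture is of no consequence because C10 is later planarised as a radical.

Step 7
Reactants: 8 tertiary alcohol
Product: 10 cesium oxalate of 8, via methyl oxalate 9 (not isolated)
Conditions: ClCOCO2Me, Et3N, DMAP (cat.), CH2Cl2, 0 °C to rt; then CsOH·H2O (1.0 equiv), THF/H2O, rt
Reagents that add atoms: methyl chlorooxoacetate, COC(=O)C(Cl)=O; cesium hydroxide, [Cs+].[OH-]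
Why: DMAP-catalysed acylation of the tertiary alcohol and selective saponification of the more electrophilic methyl ester should give the bench-stable cesium oxalate, a radical precursor that fragments with loss of two CO2.

Step 8
Reactants: 11 nerol
Product: 12 neryl TBDPS ether
Conditions: TBDPSCl, imidazole, DMF, rt
Reagents that add atoms: tert-butyl(chloro)diphenylsilane, CC(C)(C)[Si](Cl)(c1ccccc1)c1ccccc1
Why: Silylation of the primary allylic alcohol; the TBDPS ether should tolerate the acidic, oxidative, hydride, photoredox and SmI2 steps ahead and is removable by fluoride in the presence of acetates.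

Step 9
Reactants: 12 neryl TBDPS ether
Product: 14 (4Z)-6-(tert-butyldiphenylsilyloxy)-4-methylhex-4-enal, via epoxide 13 (not isolated)
Conditions: mCPBA, NaHCO3, CH2Cl2, −20 °C; then H5IO6, THF/H2O, 0 °C
Reagents that add atoms: 3-chloroperoxybenzoic acid, OOC(=O)c1cccc(Cl)c1
Why: Prilezhaev epoxidation should take place at the more electron-rich, less hindered 6,7-alkene (the 2,3-alkene is deactivated by the allylic silyloxy group), and periodic acid cleaves the epoxide to the aldehyde and acetone, which destroys the racemic epoxide stereocentre.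

Step 10
Reactants: 14 (4Z)-6-(tert-butyldiphenylsilyloxy)-4-methylhex-4-enal
Product: 15 (4Z)-6-(tert-butyldiphenylsilyloxy)-4-methylhex-4-enoic acid
Conditions: NaClO2, NaH2PO4, 2-methyl-2-butene, t-BuOH/H2O, rt
Reagents that add atoms: sodium chlorite, [Na+].[O-]Cl=O
Why: Pinnick oxidation with a hypochlorite scavenger should convert the aldehyde into the acid without touching the trisubstituted alkene or the silyl ether.

Step 11
Reactants: 15 (4Z)-6-(tert-butyldiphenylsilyloxy)-4-methylhex-4-enoic acid
Product: 18 ethyl (6Z)-8-(tert-butyldiphenylsilyloxy)-2,6-dimethylocta-2,3,6-trienoate, via acid chloride 16 (not isolated), via ketene 17 (not isolated)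
Conditions: (COCl)2, DMF (cat.), CH2Cl2, 0 °C to rt; then Ph3P=C(CH3)CO2Et, Et3N, CH2Cl2, 0 °C to rt
Reagents that add atoms: ethyl 2-(triphenylphosphoranylidene)propanoate, CCOC(=O)C(C)=P(c1ccccc1)(c1ccccc1)c1ccccc1
Why: Et3N dehydrochlorinates the acid chloride to the monosubstituted ketene, and Wittig olefination of the ketene C=O by the stabilised ylide should give the 2-methyl-2,3-allenoate (racemic allene axis, destroyed later) that supplies C7, C8 and C17.

Step 12
Reactants: 18 ethyl (6Z)-8-(tert-butyldiphenylsilyloxy)-2,6-dimethylocta-2,3,6-trienoate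
Product: 19 (6Z)-8-(tert-butyldiphenylsilyloxy)-2,6-dimethylocta-2,3,6-trien-1-ol
Conditions: DIBAL-H (2.2 equiv), CH2Cl2, −78 °C; Rochelle salt work-up
Reagents that add atoms: none
Why: DIBAL-H reduction of the allenic ester to the primary allenic alcohol at low temperature, which should leave the cumulene and the Z alkene untouched.

Step 13
Reactants: 19 (6Z)-8-(tert-butyldiphenylsilyloxy)-2,6-dimethylocta-2,3,6-trien-1-ol
Product: 20 (6Z)-8-(tert-butyldiphenylsilyloxy)-2,6-dimethylocta-2,3,6-trienal
Conditions: MnO2 (activated), CH2Cl2, rt
Reagents that add atoms: none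
Why: Activated MnO2 oxidises the α-allenic (allylic-type) alcohol to the aldehyde under neutral conditions that should not isomerise the allene to the conjugated dienal.

Step 14
Reactants: 10 cesium oxalate of 8; 20 (6Z)-8-(tert-butyldiphenylsilyloxy)-2,6-dimethylocta-2,3,6-trienal
Product: 23 (5S,7S,10S,13Z)-15-(tert-butyldiphenylsilyloxy)-7-hydroxylabda-8,13-dien-6-one, via enal nitrile 21 (not isolated), via hydroxy ketimine 22 (not isolated)
Conditions: 10 (1.5 equiv), Ir[dF(CF3)ppy]2(dtbbpy)PF6 (1 mol %), DME/DMF 3:1, H2O (10 equiv), blue LEDs, 60 °C; then solvent removed in the same flask, THF, SmI2 (4 equiv), −78 to 0 °C; pH 7 phosphate buffer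
Reagents that add atoms: water, O
Why: Proposed new method: the excited iridium photocatalyst oxidises the oxalate of 10, loss of two CO2 gives the tertiary C10 radical, and this adds to C9, the central allene carbon of 20 that is β to the aldehyde; reduction and C11-protonation of the dienolate give the tetrasubstituted enal 21, whose samarium ketyl (C7) then adds to the C6 nitrile, and hydrolysis of the resulting imine 22 gives the ketone 23. The closest known reaction types are the photoredox Giese coupling of tertiary alkyl oxalates with electron-poor alkenes and the SmI2-mediated ketyl–nitrile cyclisation of cyano ketones; new are the allenal as acceptor, the enal-derived ketyl and the telescoping of both into a (3+3) annulation. Ring B closes in the 6-exo-dig mode, the C7 ketyl carbon attacking the nitrile carbon C6. C10 is controlled by C5, because the acceptor should approach equatorially, trans to the cyano group and away from the syn-axial C4 methyl, which leaves the C10 methyl axial as in a trans-decalin; C7 is set in the ring closure, where the bulky O–Sm group should take the pseudoaxial α position to avoid allylic strain with the C8 methyl; C5 is carried over from 7. The step needs attack at C9 and not at C11, an enal with C7 cis to C10, and cyclisation in preference to ketyl dimerisation or conjugate reduction; these should be secured by the polarity match of the nucleophilic radical with the formyl-conjugated π bond, by the preference of the quaternary C10 group to lie cis to the small formyl group (the ketyl radical anion can also rotate about C8–C9), and by the six-membered intramolecular closure next to a fully substituted β-carbon. Until work-up the product is held as its nitrogen-bound samarium species, which should shield the α-ketol from over-reduction.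

Step 15
Reactants: 23 (5S,7S,10S,13Z)-15-(tert-butyldiphenylsilyloxy)-7-hydroxylabda-8,13-dien-6-one
Product: 24 (5S,6S,7S,10S,13Z)-15-(tert-butyldiphenylsilyloxy)labda-8,13-diene-6,7-diol (6β,7α)
Conditions: NaBH4, CeCl3·7H2O, MeOH, −78 to −40 °C
Reagents that add atoms: none
Why: Luche-type 1,2-reduction in which hydride should add to the C6 ketone from the α face, because the β face is shielded by the axial C4β and C10 methyl groups, giving the axial 6β-alcohol trans to the 7α-hydroxyl, while the cold, non-basic medium should prevent ketol isomerisation.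

Step 16
Reactants: 24 (5S,6S,7S,10S,13Z)-15-(tert-butyldiphenylsilyloxy)labda-8,13-diene-6,7-diol
Product: 25 (5S,6S,7S,10S,13Z)-6,7-diacetoxy-15-(tert-butyldiphenylsilyloxy)labda-8,13-diene
Conditions: Ac2O, DMAP, Et3N, CH2Cl2, 40 °C
Reagents that add atoms: acetic anhydride, CC(=O)OC(C)=O
Why: DMAP-catalysed acetylation of both secondary alcohols, with warming for the axial, 1,3-diaxially flanked 6β-hydroxyl; no stereocentre is affected.

Step 17
Reactants: 25 (5S,6S,7S,10S,13Z)-6,7-diacetoxy-15-(tert-butyldiphenylsilyloxy)labda-8,13-diene
Product: 26 (5S,6S,7S,10S,13Z)-6,7-diacetoxylabda-8,13-dien-15-ol (target)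
Conditions: HF·pyridine, pyridine/THF, 0 °C to rt
Reagents that add atoms: none
Why: Fluoride-mediated desilylation with buffered HF·pyridine should remove the TBDPS ether without acetate cleavage or migration and release the (13Z)-allylic alcohol.

Compound list
1 | geranic acid, (2E)-3,7-dimethylocta-2,6-dienoic acid | CC(C)=CCC/C(C)=C/C(O)=O | starting material
2 | rac-α-cyclogeranic acid, 2,6,6-trimethylcyclohex-2-ene-1-carboxylic acid (racemate) | CC1=CCCC(C)(C)C1C(O)=O | intermediate
3 | 1-phenylethylammonium (1S)-2,6,6-trimethylcyclohex-2-ene-1-carboxylate (the amine, a single enantiomer, is drawn without its configuration throughout) | CC([NH3+])c1ccccc1.[O-]C(=O)[C@@H]1C(C)=CCCC1(C)C | intermediate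
4 | (S)-α-cyclogeranic acid, (1S)-2,6,6-trimethylcyclohex-2-ene-1-carboxylic acid | OC(=O)[C@@H]1C(C)=CCCC1(C)C | intermediate
5 | isobutyl carbonic mixed anhydride of 4 | CC(C)COC(=O)OC(=O)[C@@H]1C(C)=CCCC1(C)C | intermediate (not isolated)
6 | (S)-α-cyclogeranamide, (1S)-2,6,6-trimethylcyclohex-2-ene-1-carboxamide | NC(=O)[C@@H]1C(C)=CCCC1(C)C | intermediate
7 | (S)-α-cyclogeranonitrile, (1S)-2,6,6-trimethylcyclohex-2-ene-1-carbonitrile | N#C[C@@H]1C(C)=CCCC1(C)C | intermediate
8 | 2-hydroxy-2,6,6-trimethylcyclohexane-1-carbonitrile, C1 spatially as in 7, both C2 epimers | N#C[C@@H]1C(C)(O)CCCC1(C)C | intermediate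
9 | methyl oxalate of 8 (mixed methyl tert-alkyl oxalate) | N#C[C@@H]1C(C)(OC(=O)C(=O)OC)CCCC1(C)C | intermediate (not isolated)
10 | cesium oxalate of 8 (cesium tert-alkyl oxalate) | N#C[C@@H]1C(C)(OC(=O)C(=O)[O-])CCCC1(C)C.[Cs+] | intermediate
11 | nerol, (2Z)-3,7-dimethylocta-2,6-dien-1-ol | CC(C)=CCC/C(C)=C\CO | starting material
12 | neryl tert-butyldiphenylsilyl ether | CC(C)=CCC/C(C)=C\CO[Si](c1ccccc1)(c1ccccc1)C(C)(C)C | intermediate
13 | 6,7-epoxide of 12 (racemic at the epoxide carbon, 2Z) | CC1(C)OC1CC/C(C)=C\CO[Si](c2ccccc2)(c2ccccc2)C(C)(C)C | intermediate (not isolated)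
14 | (4Z)-6-(tert-butyldiphenylsilyloxy)-4-methylhex-4-enal | O=CCC/C(C)=C\CO[Si](c1ccccc1)(c1ccccc1)C(C)(C)C | intermediate
15 | (4Z)-6-(tert-butyldiphenylsilyloxy)-4-methylhex-4-enoic acid | OC(=O)CC/C(C)=C\CO[Si](c1ccccc1)(c1ccccc1)C(C)(C)C | intermediate
16 | (4Z)-6-(tert-butyldiphenylsilyloxy)-4-methylhex-4-enoyl chloride | ClC(=O)CC/C(C)=C\CO[Si](c1ccccc1)(c1ccccc1)C(C)(C)C | intermediate (not isolated)
17 | (4Z)-6-(tert-butyldiphenylsilyloxy)-4-methylhexa-1,4-dien-1-one (ketene) | O=C=CC/C(C)=C\CO[Si](c1ccccc1)(c1ccccc1)C(C)(C)C | intermediate (not isolated)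
18 | ethyl (6Z)-8-(tert-butyldiphenylsilyloxy)-2,6-dimethylocta-2,3,6-trienoate (racemic allene axis) | CCOC(=O)C(C)=C=CC/C(C)=C\CO[Si](c1ccccc1)(c1ccccc1)C(C)(C)C | intermediate
19 | (6Z)-8-(tert-butyldiphenylsilyloxy)-2,6-dimethylocta-2,3,6-trien-1-ol | OCC(C)=C=CC/C(C)=C\CO[Si](c1ccccc1)(c1ccccc1)C(C)(C)C | intermediate
20 | (6Z)-8-(tert-butyldiphenylsilyloxy)-2,6-dimethylocta-2,3,6-trienal | O=CC(C)=C=CC/C(C)=C\CO[Si](c1ccccc1)(c1ccccc1)C(C)(C)C | intermediate
21 | (1S,2S)-2-[(2Z,6Z)-8-(tert-butyldiphenylsilyloxy)-2,6-dimethyl-1-oxoocta-2,6-dien-3-yl]-2,6,6-trimethylcyclohexane-1-carbonitrile | O=C/C(C)=C(/CC/C(C)=C\CO[Si](c2ccccc2)(c2ccccc2)C(C)(C)C)[C@@]1(C)CCCC(C)(C)[C@@H]1C#N | intermediate (not isolated)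
22 | (5S,7S,10S,13Z)-15-(tert-butyldiphenylsilyloxy)-6-iminolabda-8,13-dien-7-ol (7α-OH) | N=C1[C@@H](O)C(C)=C(CC/C(C)=C\CO[Si](c3ccccc3)(c3ccccc3)C(C)(C)C)[C@@]2(C)CCCC(C)(C)[C@H]12 | intermediate (not isolated)
23 | (5S,7S,10S,13Z)-15-(tert-butyldiphenylsilyloxy)-7-hydroxylabda-8,13-dien-6-one (7α-OH, 5α-H, 10β-methyl) | O=C1[C@@H](O)C(C)=C(CC/C(C)=C\CO[Si](c3ccccc3)(c3ccccc3)C(C)(C)C)[C@@]2(C)CCCC(C)(C)[C@H]12 | intermediate
24 | (5S,6S,7S,10S,13Z)-15-(tert-butyldiphenylsilyloxy)labda-8,13-diene-6,7-diol (6β,7α) | O[C@@H]1[C@@H](O)C(C)=C(CC/C(C)=C\CO[Si](c3ccccc3)(c3ccccc3)C(C)(C)C)[C@@]2(C)CCCC(C)(C)[C@H]12 | intermediate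
25 | (5S,6S,7S,10S,13Z)-6,7-diacetoxy-15-(tert-butyldiphenylsilyloxy)labda-8,13-diene | CC(=O)O[C@@H]1[C@@H](OC(C)=O)C(C)=C(CC/C(C)=C\CO[Si](c3ccccc3)(c3ccccc3)C(C)(C)C)[C@@]2(C)CCCC(C)(C)[C@H]12 | intermediate
26 | (5S,6S,7S,10S,13Z)-6,7-diacetoxylabda-8,13-dien-15-ol (6β,7α-diacetate) | CC(=O)O[C@@H]1[C@@H](OC(C)=O)C(C)=C(CC/C(C)=C\CO)[C@@]2(C)CCCC(C)(C)[C@H]12 | target

Total step count: 17 steps.
Longest linear sequence: 11 steps (steps 1–7, then 14–17; the nerol branch, steps 8–13 then 14–17, is 10).

Steps most likely to fail

Step 14 (proposed new method). What may go wrong: premature reduction or disproportionation of the tertiary radical, base-induced oligomerisation of the allenal, incomplete conjugation of a first-formed deconjugated aldehyde, protonation or dimerisation of the samarium ketyl in place of addition to the hindered nitrile, and isomerisation of the β,γ-unsaturated α-ketol to the conjugated 6-hydroxy-7-ketone during hydrolysis. Fallback, using only reaction types with direct precedent; it sets out from 10 and 18 and comes back at 23. The two bond formations are separated and the sensitive allenal is avoided: 10 and the allenoate 18 are coupled under the photoredox conditions of step 14 (Giese addition of a tertiary alkyl oxalate radical to an unsaturated ester), which should give the unsaturated ester nitrile F1. DIBAL-H at −78 °C should reduce only the ester, since the nitrile sits between two quaternary carbons, to the allylic alcohol nitrile F2. MnO2 then gives the enal 21, which is now isolated and purified, and 21 is cyclised with SmI2 in THF under visible-light irradiation (ketyl–nitrile cyclisation) and hydrolysed through 22 to 23.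

Step 13. What may go wrong: isomerisation of the α-allenic aldehyde to the conjugated 2,4-dienal or its oligomerisation on the oxidant surface or on concentration. Fallback; it sets out from 18 and comes back at 20. The aldehyde is reached by reduction instead of oxidation: 18 is converted with MeONHMe·HCl and i-PrMgCl (THF, −20 °C) into the allenic N-methoxy-N-methylamide F3, which DIBAL-H at −78 °C should reduce to 20; the cold, neutral solution of 20 is used at once in step 14.

Step 7. What may go wrong: stalled acylation of the hindered tertiary alcohol, or elimination of the tertiary oxalate toward the nitrile to give the conjugated β-isomer and loss of the C5 stereocentre. Fallback; it sets out from 7 and comes back at 21. The C10 radical is generated directly from the alkene of 7 by metal-hydride hydrogen-atom transfer (Fe(acac)3, PhSiH3, EtOH/ethylene glycol, 60 °C) in the presence of 20 (reductive olefin coupling), which bypasses 8–10. An excess of 7 is used so that hydrogen-atom transfer to the side-chain alkene of 20 stays minor, and 21 is then treated with SmI2 as in the second stage of step 14. This fallback makes no new compound (F0).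

Further compounds
F1 | step 14 | ethyl (2Z,6Z)-8-(tert-butyldiphenylsilyloxy)-3-[(1S,2S)-2-cyano-1,3,3-trimethylcyclohexyl]-2,6-dimethylocta-2,6-dienoate | CCOC(=O)/C(C)=C(/CC/C(C)=C\CO[Si](c2ccccc2)(c2ccccc2)C(C)(C)C)[C@@]1(C)CCCC(C)(C)[C@@H]1C#N
F2 | step 14 | (1S,2S)-2-[(2Z,6Z)-8-(tert-butyldiphenylsilyloxy)-1-hydroxy-2,6-dimethylocta-2,6-dien-3-yl]-2,6,6-trimethylcyclohexane-1-carbonitrile | OC/C(C)=C(/CC/C(C)=C\CO[Si](c2ccccc2)(c2ccccc2)C(C)(C)C)[C@@]1(C)CCCC(C)(C)[C@@H]1C#N
F3 | step 13 | (6Z)-8-(tert-butyldiphenylsilyloxy)-N-methoxy-N,2,6-trimethylocta-2,3,6-trienamide | CON(C)C(=O)C(C)=C=CC/C(C)=C\CO[Si](c1ccccc1)(c1ccccc1)C(C)(C)C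
F0 | step 7 | none | none
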